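**Retrosynthetic overview**
1. Target ⇐ bis-TBS ether ⇐ fourfold esterification of a 3,6-diarylbenzene-1,2,4,5-tetrol with four molecules of (2Z,4S,5S)-4,5-epoxyhex-2-enoic acid.
2. Central benzene ring ⇐ 4-alkenyl-4-hydroxycyclobutenone, by thermal 4π ring opening to a dienylketene and 6π electrocyclisation; the two outer rings are bought.
3. Cyclobutenone ⇐ 3-aryl-4-methoxycyclobutenedione (dimethyl squarate + ArLi) + (E)-1-aryl-2-methoxyvinyllithium (from ArCHO via enol ether and vinyl bromide).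
4. Epoxy acid ⇐ 5-mesyloxy-6-methyl-5,6-dihydropyran-2-one ⇐ 3,4-di-O-acetyl-L-rhamnal: the lactone fixes the Z alkene, C5 is the sugar carbon unchanged, C4 is inverted when the oxirane closes.
5. Ring order: central arene (step 4), oxirane of the acid (step 9), then esterification (step 10) and desilylation (step 11).

Assumption: 3,4-di-O-acetyl-L-rhamnal (catalogue glycal made from L-rhamnose) is bought as the only chiral material.
Abbreviations: TBS = tert-butyldimethylsilyl; Ar = 4-(tert-butyldimethylsilyloxy)phenyl.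

**Step 1**
Reactants: 1 (4-bromophenoxy)(tert-butyl)dimethylsilane; 2 dimethyl squarate
Product: 6 3-methoxy-4-[4-(tert-butyldimethylsilyloxy)phenyl]cyclobut-3-ene-1,2-dione, via aryllithium 3 (not isolated), via lithium alkoxide adduct 4 (not isolated), via trifluoroacetate 5 (not isolated)
Conditions: n-BuLi, THF, −78 °C; add to 2, THF, −78 °C; (CF3CO)2O, −78 → 0 °C; aq. NaHCO3
Reagents that add atoms: water, O
Why: Br/Li exchange and 1,2-addition of the aryllithium to one squarate carbonyl, then trifluoroacetylation of the tertiary alkoxide and hydrolytic collapse of the vinylogous orthoester on work-up (Moore–Liebeskind carbonyl transposition), give the arylcyclobutenedione without any stereocentre.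

**Step 2**
Reactants: 7 4-(tert-butyldimethylsilyloxy)benzaldehyde
Product: 8 tert-butyl[4-(2-methoxyethenyl)phenoxy]dimethylsilane (E/Z mixture)
Conditions: MeOCH2PPh3Cl, NaN(SiMe3)2, THF, 0 °C; then 7, 0 °C → rt
Reagents that add atoms: (methoxymethyl)triphenylphosphonium chloride, COC[P+](c1ccccc1)(c1ccccc1)c1ccccc1.[Cl-]
Why: Wittig methoxymethylenation gives the enol ether, whose E/Z ratio does not matter because the geometry is reset in step 3.

**Step 3**
Reactants: 8 tert-butyl[4-(2-methoxyethenyl)phenoxy]dimethylsilane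
Product: 10 (Z)-[4-(1-bromo-2-methoxyethenyl)phenoxy](tert-butyl)dimethylsilane, via dibromide 9 (not isolated)
Conditions: Br2 (1.0 equiv), CH2Cl2, −78 °C; then i-Pr2NEt, −78 °C → rt; chromatography
Reagents that add atoms: bromine, BrBr
Why: Bromine addition to the enol ether and amine-induced dehydrobromination (loss of the benzylic H and of the bromide alpha to oxygen, as in the classical preparation of (Z)-1-bromo-2-ethoxyethene) give the bromo enol ether, the Z isomer (aryl cis to H) being favoured.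

**Step 4**
Reactants: 10 (Z)-[4-(1-bromo-2-methoxyethenyl)phenoxy](tert-butyl)dimethylsilane; 6 3-methoxy-4-[4-(tert-butyldimethylsilyloxy)phenyl]cyclobut-3-ene-1,2-dione
Product: 15 2,5-bis[4-(tert-butyldimethylsilyloxy)phenyl]-3,6-dimethoxybenzene-1,4-diol, via vinyllithium 11 (not isolated), via hydroxycyclobutenone 12 (not isolated), via dienylketene 13 (not isolated), via cyclohexadienone 14 (not isolated)
Conditions: t-BuLi (2 equiv), Et2O, −78 °C; 6 in THF, −78 °C; aq. NH4Cl at −78 °C, extract; then toluene, 110 °C, argon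
Reagents that add atoms: none
Why: Br/Li exchange with retention gives the O-chelated (Z)-β-methoxyvinyllithium (kept cold in Et2O, like (Z)-2-ethoxyvinyllithium), which adds to the ketone-like carbonyl next to the methoxy-bearing carbon of 6; on heating, torquoselective conrotatory 4π electrocyclic ring opening (OH outward), 6π electrocyclisation of the dienylketene and enolisation (Moore benzannulation) form the central ring, the only stereocentres being transient and racemic.

**Step 5**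
Reactants: 15 2,5-bis[4-(tert-butyldimethylsilyloxy)phenyl]-3,6-dimethoxybenzene-1,4-diol
Product: 17 3,6-bis[4-(tert-butyldimethylsilyloxy)phenyl]benzene-1,2,4,5-tetrol, via bis(chlorodioxaborole) 16 (not isolated)
Conditions: BCl3 (5 equiv), CH2Cl2, −78 → 0 °C; degassed H2O, 0 °C, argon; used at once
Reagents that add atoms: none
Why: BCl3 first binds the two free phenols, and the adjacent, doubly ortho-flanked methoxy groups are then cleaved by chelation-assisted Lewis-acid ether cleavage, while the non-chelating aryl silyl ethers survive at or below 0 °C.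

**Step 6**
Reactants: 18 3,4-di-O-acetyl-L-rhamnal
Product: 20 (2S,3R)-2-methyl-6-oxo-3,6-dihydro-2H-pyran-3-yl acetate, via anomeric perester 19 (not isolated)
Conditions: mCPBA, BF3·OEt2, CH2Cl2, −20 °C
Reagents that add atoms: 3-chloroperoxybenzoic acid, OOC(=O)c1cccc(Cl)c1
Why: Ferrier-type allylic ionisation (loss of the C3 acetate), capture at C1 by the peracid and fragmentation of the perester give the 2,3-unsaturated δ-lactone; C4 and C5 of L-rhamnose are untouched and the future alkene is locked cis in the ring.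

**Step 7**
Reactants: 20 (2S,3R)-2-methyl-6-oxo-3,6-dihydro-2H-pyran-3-yl acetate
Product: 21 (5R,6S)-5-hydroxy-6-methyl-5,6-dihydro-2H-pyran-2-one
Conditions: HCl (1.25 M in MeOH), 0 °C → rt
Reagents that add atoms: none
Why: Acid-catalysed transesterification removes the acetate faster than it attacks the less electrophilic conjugated lactone carbonyl, and no C–O bond at a stereocentre is broken.

**Step 8**
Reactants: 21 (5R,6S)-5-hydroxy-6-methyl-5,6-dihydro-2H-pyran-2-one
Product: 22 (2S,3R)-2-methyl-6-oxo-3,6-dihydro-2H-pyran-3-yl methanesulfonate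
Conditions: MsCl, Et3N, CH2Cl2, −20 → 0 °C
Reagents that add atoms: methanesulfonyl chloride, CS(=O)(=O)Cl
Why: O-Sulfonylation of the secondary alcohol (retention at carbon) makes O4 of the sugar the leaving group while O5 stays tied up in the lactone, so the later inversion can only occur at C4.

**Step 9**
Reactants: 22 (2S,3R)-2-methyl-6-oxo-3,6-dihydro-2H-pyran-3-yl methanesulfonate
Product: 24 (2Z)-3-[(2S,3S)-3-methyloxiran-2-yl]prop-2-enoic acid, via ring-opened hydroxy mesylate salt 23 (not isolated)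
Conditions: LiOH·H2O (2.1 equiv), THF/H2O 3:1, 0 °C; then 1 M HCl to pH 4 at 0 °C, EtOAc extraction; used at once
Reagents that add atoms: lithium hydroxide, [Li+].[OH-]
Why: Hydroxide opens the lactone by acyl substitution (Z geometry kept) and the freed C5 alkoxide displaces the neighbouring mesylate in an intramolecular SN2 reaction (3-exo-tet epoxide closure), which inverts C4 (R to S) and keeps C5 (S), so the erythro sugar diol becomes the trans-(4S,5S)-epoxide.

**Step 10**
Reactants: 17 3,6-bis[4-(tert-butyldimethylsilyloxy)phenyl]benzene-1,2,4,5-tetrol; 24 (2Z)-3-[(2S,3S)-3-methyloxiran-2-yl]prop-2-enoic acid (four molecules of the acid are taken up per molecule of the tetrol)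
Product: 26 3,6-bis[4-(tert-butyldimethylsilyloxy)phenyl]benzene-1,2,4,5-tetrayl tetrakis{(2Z)-3-[(2S,3S)-3-methyloxiran-2-yl]prop-2-enoate}, via O-acylisourea 25 (not isolated)
Conditions: 24 (6 equiv), EDC·HCl (6.5 equiv), DMAP (0.4 equiv), CH2Cl2, 0 °C → rt, argon
Reagents that add atoms: epoxy acid 24 (the three further equivalents that end up in the product), C[C@@H]1O[C@H]1/C=C\C(=O)O.C[C@@H]1O[C@H]1/C=C\C(=O)O.C[C@@H]1O[C@H]1/C=C\C(=O)O
Why: Fourfold Steglich esterification (carbodiimide activation of each of the four acid molecules, DMAP acyl transfer) acylates all four phenolic hydroxyls under near-neutral conditions at low temperature, so the epoxides, the Z alkenes and all stereocentres are untouched.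

**Step 11**
Reactants: 26 the bis-TBS tetraester
Product: 27 CNP0249571.1, 3,6-bis(4-hydroxyphenyl)benzene-1,2,4,5-tetrayl tetrakis{(2Z)-3-[(2S,3S)-3-methyloxiran-2-yl]prop-2-enoate}
Conditions: TBAF (2.4 equiv), AcOH (3 equiv), THF, 0 °C, 30 min
Reagents that add atoms: none
Why: Fluoride-mediated desilylation cleaves the two aryl silyl ethers within minutes, and the acetic acid buffer keeps the medium non-basic so the four aryl esters and the epoxides survive.

**Compound list**
1 | (4-bromophenoxy)(tert-butyl)dimethylsilane | CC(C)(C)[Si](C)(C)Oc1ccc(Br)cc1 | starting material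
2 | dimethyl squarate (3,4-dimethoxycyclobut-3-ene-1,2-dione) | COC1=C(OC)C(=O)C1=O | starting material
3 | [4-(tert-butyldimethylsilyloxy)phenyl]lithium | [Li]c1ccc(O[Si](C)(C)C(C)(C)C)cc1 | intermediate
4 | lithium 1-[4-(tert-butyldimethylsilyloxy)phenyl]-2,3-dimethoxy-4-oxocyclobut-2-en-1-olate (racemic) | COC1=C(OC)C([O-])(c2ccc(O[Si](C)(C)C(C)(C)C)cc2)C1=O.[Li+] | intermediate
5 | 1-[4-(tert-butyldimethylsilyloxy)phenyl]-2,3-dimethoxy-4-oxocyclobut-2-en-1-yl trifluoroacetate (racemic) | COC1=C(OC)C(OC(=O)C(F)(F)F)(c2ccc(O[Si](C)(C)C(C)(C)C)cc2)C1=O | intermediate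
6 | 3-methoxy-4-[4-(tert-butyldimethylsilyloxy)phenyl]cyclobut-3-ene-1,2-dione | COC1=C(c2ccc(O[Si](C)(C)C(C)(C)C)cc2)C(=O)C1=O | intermediate
7 | 4-(tert-butyldimethylsilyloxy)benzaldehyde | CC(C)(C)[Si](C)(C)Oc1ccc(C=O)cc1 | starting material
8 | tert-butyl[4-(2-methoxyethenyl)phenoxy]dimethylsilane (E/Z mixture, geometry left open) | COC=Cc1ccc(O[Si](C)(C)C(C)(C)C)cc1 | intermediate
9 | tert-butyl[4-(1,2-dibromo-2-methoxyethyl)phenoxy]dimethylsilane (diastereomer mixture) | COC(Br)C(Br)c1ccc(O[Si](C)(C)C(C)(C)C)cc1 | intermediate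
10 | (Z)-[4-(1-bromo-2-methoxyethenyl)phenoxy](tert-butyl)dimethylsilane | CO/C=C(\Br)c1ccc(O[Si](C)(C)C(C)(C)C)cc1 | intermediate
11 | (E)-{1-[4-(tert-butyldimethylsilyloxy)phenyl]-2-methoxyethenyl}lithium (Li cis to OMe) | CO/C=C(\[Li])c1ccc(O[Si](C)(C)C(C)(C)C)cc1 | intermediate
12 | 4-hydroxy-3-methoxy-2-Ar-4-[(Z)-2-methoxy-1-Ar-ethenyl]cyclobut-2-en-1-one (racemic) | CO/C=C(/c1ccc(O[Si](C)(C)C(C)(C)C)cc1)C1(O)C(OC)=C(c2ccc(O[Si](C)(C)C(C)(C)C)cc2)C1=O | intermediate
13 | (3Z,5Z)-4-hydroxy-3,6-dimethoxy-2,5-bis-Ar-hexa-1,3,5-trien-1-one (dienylketene) | CO/C=C(/c1ccc(O[Si](C)(C)C(C)(C)C)cc1)\C(O)=C(\OC)C(=C=O)c1ccc(O[Si](C)(C)C(C)(C)C)cc1 | intermediate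
14 | 4-hydroxy-3,6-dimethoxy-2,5-bis-Ar-cyclohexa-2,4-dien-1-one (racemic) | COC1C(=O)C(c2ccc(O[Si](C)(C)C(C)(C)C)cc2)=C(OC)C(O)=C1c1ccc(O[Si](C)(C)C(C)(C)C)cc1 | intermediate
15 | 2,5-bis[4-(tert-butyldimethylsilyloxy)phenyl]-3,6-dimethoxybenzene-1,4-diol | COc1c(O)c(-c2ccc(O[Si](C)(C)C(C)(C)C)cc2)c(OC)c(O)c1-c1ccc(O[Si](C)(C)C(C)(C)C)cc1 | intermediate
16 | 2,6-dichloro-4,8-bis-Ar-benzo[1,2-d:4,5-d']bis[1,3,2]dioxaborole | ClB1Oc2c(O1)c(-c1ccc(O[Si](C)(C)C(C)(C)C)cc1)c1OB(Cl)Oc1c2-c1ccc(O[Si](C)(C)C(C)(C)C)cc1 | intermediate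
17 | 3,6-bis[4-(tert-butyldimethylsilyloxy)phenyl]benzene-1,2,4,5-tetrol | Oc1c(O)c(-c2ccc(O[Si](C)(C)C(C)(C)C)cc2)c(O)c(O)c1-c1ccc(O[Si](C)(C)C(C)(C)C)cc1 | intermediate
18 | 3,4-di-O-acetyl-L-rhamnal, (2S,3S,4S)-2-methyl-3,4-dihydro-2H-pyran-3,4-diyl diacetate | C[C@@H]1OC=C[C@H](OC(C)=O)[C@H]1OC(C)=O | starting material
19 | 4-O-acetyl-2,3,6-trideoxy-L-erythro-hex-2-enopyranosyl 3-chloroperoxybenzoate (anomer mixture) | C[C@@H]1OC(OOC(=O)c2cccc(Cl)c2)C=C[C@H]1OC(C)=O | intermediate
20 | (2S,3R)-2-methyl-6-oxo-3,6-dihydro-2H-pyran-3-yl acetate | C[C@@H]1OC(=O)C=C[C@H]1OC(C)=O | intermediate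
21 | (5R,6S)-5-hydroxy-6-methyl-5,6-dihydro-2H-pyran-2-one | C[C@@H]1OC(=O)C=C[C@H]1O | intermediate
22 | (2S,3R)-2-methyl-6-oxo-3,6-dihydro-2H-pyran-3-yl methanesulfonate | C[C@@H]1OC(=O)C=C[C@H]1OS(C)(=O)=O | intermediate
23 | lithium (2Z,4R,5S)-5-hydroxy-4-(methanesulfonyloxy)hex-2-enoate | C[C@H](O)[C@H](OS(C)(=O)=O)/C=C\C(=O)[O-].[Li+] | intermediate
24 | (2Z)-3-[(2S,3S)-3-methyloxiran-2-yl]prop-2-enoic acid, i.e. (2Z,4S,5S)-4,5-epoxyhex-2-enoic acid | C[C@@H]1O[C@H]1/C=C\C(=O)O | intermediate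
25 | O-acylisourea of 24 and EDC | C[C@@H]1O[C@H]1/C=C\C(=O)OC(=NCC)NCCCN(C)C | intermediate
26 | bis-TBS ether of the target tetraester | C[C@@H]1O[C@H]1/C=C\C(=O)Oc1c(OC(=O)/C=C\[C@@H]2O[C@H]2C)c(-c2ccc(O[Si](C)(C)C(C)(C)C)cc2)c(OC(=O)/C=C\[C@@H]2O[C@H]2C)c(OC(=O)/C=C\[C@@H]2O[C@H]2C)c1-c1ccc(O[Si](C)(C)C(C)(C)C)cc1 | intermediate
27 | CNP0249571.1 | C[C@@H]1O[C@H]1/C=C\C(=O)Oc1c(OC(=O)/C=C\[C@@H]2O[C@H]2C)c(-c2ccc(O)cc2)c(OC(=O)/C=C\[C@@H]2O[C@H]2C)c(OC(=O)/C=C\[C@@H]2O[C@H]2C)c1-c1ccc(O)cc1 | target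

**Totals**
Total steps: 11. Longest linear sequence: 6 steps (7 → 8 → 10 → 15 → 17 → 26 → 27, or equally 18 → 20 → 21 → 22 → 24 → 26 → 27).

**Three steps most likely to fail**

Step 10 (four hindered, oxidation-prone hydroxyls; an acid that can lactonise, and a Z alkene that DMAP can isomerise). Fallback: setting out from 24, cyanuric fluoride/pyridine (CH2Cl2, −20 °C) gives the isolable acyl fluoride (2Z)-3-[(2S,3S)-3-methyloxiran-2-yl]prop-2-enoyl fluoride F5. Four equivalents of F5 (used in slight excess) acylate the tetraphenoxide of 17 (i-Pr2NEt, MeCN, 0 °C → rt) without carbodiimide or acylpyridinium intermediates and come back to the route at 26.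

Step 5 (selective cleavage of the two central methyl ethers while the aryl silyl ethers stay; air-sensitive product). Fallback: setting out from 15, excess BBr3 (CH2Cl2, −78 °C → rt, aqueous work-up) removes both methyl and both silyl groups to give leucoatromentin F2. Air oxidises F2 in the same work-up to the stable quinone atromentin F3. TBSCl/imidazole (DMF, 0 °C) then silylates only the two outer phenols, because silyl derivatives of the vinylogous-acid quinone hydroxyls do not survive aqueous work-up, giving the bis-silyl quinone F4. Na2S2O4 (THF/H2O, argon) reduces F4 and comes back to the route at 17.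

Step 3 (labile dibromide on an electron-rich arene; step 4 needs geometrically pure Z-10 for the chelated vinyllithium). Fallback: setting out from 8, bromomethoxylation with NBS in MeOH (0 °C) gives the isolable bromo acetal tert-butyl[4-(1-bromo-2,2-dimethoxyethyl)phenoxy]dimethylsilane F1. Me3SiOTf/i-Pr2NEt (CH2Cl2, −20 °C → rt, acetal-to-enol-ether elimination) then removes methanol from F1 and comes back to the route at 10.

**Further compounds**
F1 | step 3 | tert-butyl[4-(1-bromo-2,2-dimethoxyethyl)phenoxy]dimethylsilane (racemic) | COC(OC)C(Br)c1ccc(O[Si](C)(C)C(C)(C)C)cc1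
F2 | step 5 | leucoatromentin, 3,6-bis(4-hydroxyphenyl)benzene-1,2,4,5-tetrol | Oc1ccc(cc1)-c1c(O)c(O)c(-c2ccc(O)cc2)c(O)c1O
F3 | step 5 | atromentin, 2,5-dihydroxy-3,6-bis(4-hydroxyphenyl)cyclohexa-2,5-diene-1,4-dione | O=C1C(O)=C(c2ccc(O)cc2)C(=O)C(O)=C1c1ccc(O)cc1
F4 | step 5 | 2,5-dihydroxy-3,6-bis[4-(tert-butyldimethylsilyloxy)phenyl]cyclohexa-2,5-diene-1,4-dione | O=C1C(O)=C(c2ccc(O[Si](C)(C)C(C)(C)C)cc2)C(=O)C(O)=C1c1ccc(O[Si](C)(C)C(C)(C)C)cc1
F5 | step 10 | (2Z)-3-[(2S,3S)-3-methyloxiran-2-yl]prop-2-enoyl fluoride | C[C@@H]1O[C@H]1/C=C\C(F)=O
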